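**Strategy.** Everything rests on opening ring C at C4–C4a. C8a, which carries O1, lies para to C6 on ring A, and O5 and O7 bear the same benzyl group, so the two carbons ortho to O1 (C4a and C8) are equivalent: one intramolecular Friedel–Crafts acylation closes ring C and can only give the 6-aryl flavanone, with C2 untouched. Its precursor is an (R)-3-aryloxy-3-arylpropanoic acid in which ring B carries a benzyl carbonate and the aryloxy group is the benzylated ring A–ring E–flavone unit; C2 is set beforehand by Mitsunobu inversion of an (S)-β-hydroxy ester. A single hydrogenolysis then releases all seven hydroxyl groups.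

Key step: step 18

Labels: flavanone atoms O1 to C8a (rings A and C, ring B on C2); ring E is the catechol ring (E1 on the flavone, E6 on C6); rings F and G are the pyranone and benzo rings of the flavone.

Remark: the target defines only C2, so the C6–E6 biaryl axis (three ortho substituents) is treated as configurationally undefined and rotamers about it count as one compound.

**Route**

Step 1
Reactants: 1 2,4,6-trihydroxybenzaldehyde
Product: 2 2,6-dihydroxy-4-(methoxymethoxy)benzaldehyde
Conditions: MOMCl (1.0 equiv), i-Pr2NEt, THF, −10 → 0 °C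
Reagents that add atoms: chloromethyl methyl ether, COCCl
Why: Selective O-alkylation (Williamson-type acetal formation) is expected at the 4-hydroxyl, the most acidic one and the only one that cannot chelate the formyl oxygen, so that this oxygen (the later O8a) carries a group different from the benzyl groups to come; any bis-ether is removed by chromatography.

Step 2
Reactants: 2 2,6-dihydroxy-4-(methoxymethoxy)benzaldehyde
Product: 3 2,6-bis(benzyloxy)-4-(methoxymethoxy)benzaldehyde
Conditions: BnBr (2.5 equiv), K2CO3, DMF, 60 °C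
Reagents that add atoms: benzyl bromide, BrCc1ccccc1
Why: Williamson ether synthesis in warm DMF should alkylate both chelated ortho hydroxyls (the later O5 and O7), and the MOM acetal is inert to carbonate base.

Step 3
Reactants: 3 2,6-bis(benzyloxy)-4-(methoxymethoxy)benzaldehyde
Product: 4 2,6-bis(benzyloxy)-4-(methoxymethoxy)benzoic acid
Conditions: NaClO2, NaH2PO4, 2-methyl-2-butene, t-BuOH/THF/H2O, 0 °C → rt
Reagents that add atoms: sodium chlorite, [Na+].[O-]Cl=O
Why: Pinnick oxidation converts the hindered aldehyde into the acid at a buffered pH near 4 that the MOM acetal tolerates, while the excess alkene traps hypochlorous acid before it can chlorinate the electron-rich ring.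

Step 4
Reactants: 4 2,6-bis(benzyloxy)-4-(methoxymethoxy)benzoic acid
Product: 5 1,3-bis(benzyloxy)-2-iodo-5-(methoxymethoxy)benzene
Conditions: I2 (2 equiv), K3PO4 (1 equiv), MeCN, 80 °C
Reagents that add atoms: iodine, [I][I]
Why: Ipso-iododecarboxylation (a metal-free Hunsdiecker-type halodecarboxylation known for ortho-alkoxybenzoic acids) should place iodine exactly on the carbon that carried the carboxylate, because this carbon is activated by three oxygen substituents and loses CO2 after attack of iodine; the phosphate keeps the medium non-acidic for the MOM group.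

Step 5
Reactants: 6 methyl 3,4-dihydroxybenzoate
Product: 7 methyl 3,4-bis(benzyloxy)benzoate
Conditions: BnBr (2.2 equiv), K2CO3, DMF, 60 °C
Reagents that add atoms: benzyl bromide, BrCc1ccccc1
Why: Williamson ether synthesis on both catechol hydroxyls; the methyl ester survives carbonate in DMF.

Step 6
Reactants: 7 methyl 3,4-bis(benzyloxy)benzoate
Product: 8 methyl 4,5-bis(benzyloxy)-2-bromobenzoate
Conditions: Br2 (1.05 equiv), NaOAc, AcOH, rt
Reagents that add atoms: bromine, BrBr
Why: Electrophilic aromatic bromination should occur para to the 3-benzyloxy group, at the carbon ortho to the ester (the later E6), as is the rule for 3,4-dialkoxybenzoates, and acetate buffers the HBr that could cleave benzyl ethers.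

Step 7
Reactants: 8 methyl 4,5-bis(benzyloxy)-2-bromobenzoate
Product: 9 methyl 4,5-bis(benzyloxy)-2-(4,4,5,5-tetramethyl-1,3,2-dioxaborolan-2-yl)benzoate
Conditions: B2pin2, PdCl2(dppf) (3 mol %), KOAc, 1,4-dioxane, 90 °C
Reagents that add atoms: bis(pinacolato)diboron, CC1(C)OB(OC1(C)C)B1OC(C)(C)C(C)(C)O1
Why: Miyaura borylation of the aryl bromide through zerovalent palladium formed in situ; the weak base acetate avoids coupling of the product with unreacted bromide and leaves the methyl ester intact.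

Step 8
Reactants: 5 1,3-bis(benzyloxy)-2-iodo-5-(methoxymethoxy)benzene; 9 methyl 4,5-bis(benzyloxy)-2-(4,4,5,5-tetramethyl-1,3,2-dioxaborolan-2-yl)benzoate
Product: 10 methyl 4,5-bis(benzyloxy)-2-[2,6-bis(benzyloxy)-4-(methoxymethoxy)phenyl]benzoate
Conditions: Pd(OAc)2 (5 mol %), SPhos (10 mol %), K3PO4, toluene/H2O, 90 °C
Reagents that add atoms: none
Why: Suzuki–Miyaura coupling with a bulky electron-rich biarylphosphine suited to tri-ortho-substituted biaryls; boron sits on the ester-bearing ring because a 2,6-dialkoxyarylboron reagent would protodeboronate, and the iodide on ring A ensures fast oxidative addition.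

Step 9
Reactants: 10 methyl 4,5-bis(benzyloxy)-2-[2,6-bis(benzyloxy)-4-(methoxymethoxy)phenyl]benzoate
Product: 11 4,5-bis(benzyloxy)-2-[2,6-bis(benzyloxy)-4-(methoxymethoxy)phenyl]benzoic acid
Conditions: LiOH·H2O, THF/MeOH/H2O, 60 °C; then 1 M HCl to pH 3–4, 0 °C
Reagents that add atoms: lithium hydroxide, [Li+].[OH-]
Why: Saponification of the hindered methyl ester by hydroxide, followed by a cold and mild acidification that spares the MOM acetal.

Step 10
Reactants: 12 2,4,6-trihydroxyacetophenone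
Product: 13 1-[2,4-bis(benzyloxy)-6-hydroxyphenyl]ethan-1-one
Conditions: BnBr (2.1 equiv), K2CO3, acetone, reflux
Reagents that add atoms: benzyl bromide, BrCc1ccccc1
Why: Williamson ether synthesis that should stop after two benzylations because the remaining ortho hydroxyl is held in a strong hydrogen bond to the acetyl group; this hydroxyl later becomes the ring oxygen of ring F.

Step 11
Reactants: 11 4,5-bis(benzyloxy)-2-[2,6-bis(benzyloxy)-4-(methoxymethoxy)phenyl]benzoic acid; 13 1-[2,4-bis(benzyloxy)-6-hydroxyphenyl]ethan-1-one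
Product: 14 2-acetyl-3,5-bis(benzyloxy)phenyl 4,5-bis(benzyloxy)-2-[2,6-bis(benzyloxy)-4-(methoxymethoxy)phenyl]benzoate
Conditions: EDC·HCl, DMAP, CH2Cl2, rt
Reagents that add atoms: none
Why: Steglich esterification acylates the only free hydroxyl of 13 under neutral carbodiimide activation, which avoids an acid chloride of 11 that could lactonise onto an ortho benzyloxy group.

Step 12
Reactants: 14 2-acetyl-3,5-bis(benzyloxy)phenyl 4,5-bis(benzyloxy)-2-[2,6-bis(benzyloxy)-4-(methoxymethoxy)phenyl]benzoate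
Product: 17 5,7-bis(benzyloxy)-2-{4,5-bis(benzyloxy)-2-[2,6-bis(benzyloxy)-4-hydroxyphenyl]phenyl}-4H-chromen-4-one, via 1,3-diketone 15 (not isolated), via MOM-protected flavone 16 (not isolated)
Conditions: KOt-Bu, THF, 0 °C → rt; then conc. HCl, MeOH, 55 °C
Reagents that add atoms: none
Why: Baker–Venkataraman rearrangement (intramolecular Claisen acyl transfer from oxygen to the acetyl enolate) gives the 1,3-diketone, and methanolic HCl then effects cyclodehydration to the flavone and, in the same pot, methanolysis of the MOM acetal, which frees the O8a phenol without any oxidant that could attack the phloroglucinol-type ring A.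

Step 13
Reactants: 18 4-hydroxybenzoic acid
Product: 19 4-{[(benzyloxy)carbonyl]oxy}benzoic acid
Conditions: CbzCl, NaOH, H2O/THF, 0 °C; then 1 M HCl
Reagents that add atoms: benzyl chloroformate, O=C(Cl)OCc1ccccc1
Why: Schotten–Baumann acylation, in which the phenoxide is far more nucleophilic than the carboxylate, installs the aryl benzyl carbonate, an electron-poor ring B protecting group that leaves in the final hydrogenolysis.

Step 14
Reactants: 19 4-{[(benzyloxy)carbonyl]oxy}benzoic acid
Product: 21 tert-butyl 3-(4-{[(benzyloxy)carbonyl]oxy}phenyl)-3-oxopropanoate, via acid chloride 20 (not isolated)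
Conditions: (COCl)2, cat. DMF, CH2Cl2, 0 °C → rt, evaporate; then KO2CCH2CO2t-Bu, MgCl2, Et3N, MeCN, 0 °C → rt; cold 1 M HCl
Reagents that add atoms: potassium 3-(tert-butoxy)-3-oxopropanoate, [K+].[O-]C(=O)CC(=O)OC(C)(C)C
Why: The acid chloride C-acylates the magnesium enolate of the malonate half-ester and the acylmalonate loses CO2 on acidic work-up (Masamune–Claisen-type homologation), so C3, C4 and the tert-butyl ester arrive without a strong base that would attack the aryl carbonate.

Step 15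
Reactants: 21 tert-butyl 3-(4-{[(benzyloxy)carbonyl]oxy}phenyl)-3-oxopropanoate
Product: 22 tert-butyl (3S)-3-(4-{[(benzyloxy)carbonyl]oxy}phenyl)-3-hydroxypropanoate
Conditions: RuCl[(S,S)-TsDPEN](p-cymene) (1 mol %), HCO2H/Et3N (5:2), CH2Cl2, 30 °C
Reagents that add atoms: none
Why: Noyori–Ikariya asymmetric transfer hydrogenation, in which the (S,S)-TsDPEN ligand fixes the face of hydride delivery in the six-membered Ru–H/N–H transition state with the aryl group next to the η6-arene, should give the S carbinol as for other aryl ketones (aryl ranks above CH2CO2t-Bu), and the mild formate medium leaves carbonate and ester untouched.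

Step 16
Reactants: 17 flavone phenol (free O8a hydroxyl); 22 tert-butyl (3S)-3-(4-{[(benzyloxy)carbonyl]oxy}phenyl)-3-hydroxypropanoate
Product: 23 tert-butyl (3R)-3-(4-{[(benzyloxy)carbonyl]oxy}phenyl)-3-(3,5-bis(benzyloxy)-4-{4,5-bis(benzyloxy)-2-[5,7-bis(benzyloxy)-4-oxo-4H-chromen-2-yl]phenyl}phenoxy)propanoate
Conditions: PPh3, DIAD, toluene, 0 °C → rt
Reagents that add atoms: none
Why: Mitsunobu etherification, in which the unhindered phenol of 17 displaces the alkoxyphosphonium group in an SN2 reaction with inversion, turns the S carbinol into the R ether (the priority order O > aryl > CH2 is unchanged), while the electron-poor carbonate on ring B disfavours an SN1 pathway and the low temperature in toluene limits elimination to the cinnamate.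

Step 17
Reactants: 23 tert-butyl ester of the (3R)-aryl ether
Product: 24 (3R)-3-(4-{[(benzyloxy)carbonyl]oxy}phenyl)-3-(3,5-bis(benzyloxy)-4-{4,5-bis(benzyloxy)-2-[5,7-bis(benzyloxy)-4-oxo-4H-chromen-2-yl]phenyl}phenoxy)propanoic acid
Conditions: TFA/CH2Cl2 (1:4), 1,3-dimethoxybenzene (10 equiv), 0 °C → rt
Reagents that add atoms: none
Why: Acidolysis of the tert-butyl ester (alkyl–oxygen cleavage) frees the acid without base, which would trigger E1cB loss of the β-aryloxy group and cleave the carbonate; the scavenger intercepts tert-butyl cations before they alkylate ring A, and the carbonate-bearing ring B keeps the benzylic ether from ionising.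

Step 18
Reactants: 24 (3R)-3-aryloxy-3-arylpropanoic acid
Product: 26 benzyl 4-[(2R)-5,7-bis(benzyloxy)-6-{4,5-bis(benzyloxy)-2-[5,7-bis(benzyloxy)-4-oxo-4H-chromen-2-yl]phenyl}-4-oxo-3,4-dihydro-2H-chromen-2-yl]phenyl carbonate, via mixed trifluoroacetic anhydride 25 (not isolated)
Conditions: (CF3CO)2O (3 equiv), CH2Cl2, 0 °C → rt; pH 7 buffer quench
Reagents that add atoms: none
Why: TFAA turns acid 24 into the mixed trifluoroacetic anhydride 25, whose acyl carbon (or the acylium ion that it releases) is attacked by a ring A carbon ortho to O1; loss of the proton from the Wheland intermediate restores the arene and forms the C4–C4a bond. The closest known reaction is the intramolecular Friedel–Crafts acylation of 3-aryloxypropanoic acids to chroman-4-ones. Ring C closes as a six-membered ring in the 6-exo-trig mode, with the attacked carbonyl group outside the new ring. No stereocentre is created: C2 keeps its R configuration because none of its bonds is made or broken, and the benzyl carbonate on ring B holds back ionisation of the benzylic C2–O1 bond in the acidic medium. The step needs site selectivity, and the substrate supplies it: C4a and C8 are exchanged by the local twofold axis through C8a and C6 (O5 and O7 carry the same group), so either attack gives the same 6-aryl constitution, whereas rings E and G cannot reach the acyl carbon through a small ring and ring G is deactivated by its pyranone carbonyl. The attacked carbon is activated ortho, ortho and para by O1, O5 and O7, so no metal Lewis acid is needed and the benzyl ethers and the carbonate should survive.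

Step 19
Reactants: 26 protected (2R)-flavanone
Product: 27 (2R)-6-[2-(5,7-dihydroxy-4-oxo-4H-chromen-2-yl)-4,5-dihydroxyphenyl]-5,7-dihydroxy-2-(4-hydroxyphenyl)-2,3-dihydro-4H-chromen-4-one
Conditions: H2 (1 atm), 10% Pd/C, THF/MeOH, rt
Reagents that add atoms: none
Why: Catalytic hydrogenolysis cleaves the six benzyl ethers and the benzyl carbonate (which then loses CO2) under neutral conditions, so C2 cannot epimerise through the chalcone; the reaction is stopped at full debenzylation, before the slower reduction of the flavone double bond or of the cyclic benzylic C2–O1 bond sets in.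

**Compound list**

1 | 2,4,6-trihydroxybenzaldehyde | O=Cc1c(O)cc(O)cc1O | starting material
2 | 2,6-dihydroxy-4-(methoxymethoxy)benzaldehyde | O=Cc1c(O)cc(OCOC)cc1O | intermediate
3 | 2,6-bis(benzyloxy)-4-(methoxymethoxy)benzaldehyde | O=Cc1c(OCc2ccccc2)cc(OCOC)cc1OCc1ccccc1 | intermediate
4 | 2,6-bis(benzyloxy)-4-(methoxymethoxy)benzoic acid | OC(=O)c1c(OCc2ccccc2)cc(OCOC)cc1OCc1ccccc1 | intermediate
5 | 1,3-bis(benzyloxy)-2-iodo-5-(methoxymethoxy)benzene | COCOc1cc(OCc2ccccc2)c(I)c(OCc2ccccc2)c1 | intermediate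
6 | methyl 3,4-dihydroxybenzoate | COC(=O)c1ccc(O)c(O)c1 | starting material
7 | methyl 3,4-bis(benzyloxy)benzoate | COC(=O)c1ccc(OCc2ccccc2)c(OCc2ccccc2)c1 | intermediate
8 | methyl 4,5-bis(benzyloxy)-2-bromobenzoate | COC(=O)c1cc(OCc2ccccc2)c(OCc2ccccc2)cc1Br | intermediate
9 | methyl 4,5-bis(benzyloxy)-2-(4,4,5,5-tetramethyl-1,3,2-dioxaborolan-2-yl)benzoate | COC(=O)c1cc(OCc2ccccc2)c(OCc2ccccc2)cc1B1OC(C)(C)C(C)(C)O1 | intermediate
10 | methyl 4,5-bis(benzyloxy)-2-[2,6-bis(benzyloxy)-4-(methoxymethoxy)phenyl]benzoate | COC(=O)c1cc(OCc2ccccc2)c(OCc2ccccc2)cc1-c1c(OCc2ccccc2)cc(OCOC)cc1OCc1ccccc1 | intermediate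
11 | 4,5-bis(benzyloxy)-2-[2,6-bis(benzyloxy)-4-(methoxymethoxy)phenyl]benzoic acid | OC(=O)c1cc(OCc2ccccc2)c(OCc2ccccc2)cc1-c1c(OCc2ccccc2)cc(OCOC)cc1OCc1ccccc1 | intermediate
12 | 2,4,6-trihydroxyacetophenone | CC(=O)c1c(O)cc(O)cc1O | starting material
13 | 1-[2,4-bis(benzyloxy)-6-hydroxyphenyl]ethan-1-one | CC(=O)c1c(O)cc(OCc2ccccc2)cc1OCc1ccccc1 | intermediate
14 | 2-acetyl-3,5-bis(benzyloxy)phenyl 4,5-bis(benzyloxy)-2-[2,6-bis(benzyloxy)-4-(methoxymethoxy)phenyl]benzoate | CC(=O)c1c(OC(=O)c2cc(OCc3ccccc3)c(OCc3ccccc3)cc2-c2c(OCc3ccccc3)cc(OCOC)cc2OCc2ccccc2)cc(OCc2ccccc2)cc1OCc1ccccc1 | intermediate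
15 | 1-[2,4-bis(benzyloxy)-6-hydroxyphenyl]-3-{4,5-bis(benzyloxy)-2-[2,6-bis(benzyloxy)-4-(methoxymethoxy)phenyl]phenyl}propane-1,3-dione (not isolated) | O=C(CC(=O)c1cc(OCc2ccccc2)c(OCc2ccccc2)cc1-c1c(OCc2ccccc2)cc(OCOC)cc1OCc1ccccc1)c1c(O)cc(OCc2ccccc2)cc1OCc1ccccc1 | intermediate
16 | 5,7-bis(benzyloxy)-2-{4,5-bis(benzyloxy)-2-[2,6-bis(benzyloxy)-4-(methoxymethoxy)phenyl]phenyl}-4H-chromen-4-one (not isolated) | COCOc1cc(OCc2ccccc2)c(-c2cc(OCc3ccccc3)c(OCc3ccccc3)cc2-c2cc(=O)c3c(OCc4ccccc4)cc(OCc4ccccc4)cc3o2)c(OCc2ccccc2)c1 | intermediate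
17 | 5,7-bis(benzyloxy)-2-{4,5-bis(benzyloxy)-2-[2,6-bis(benzyloxy)-4-hydroxyphenyl]phenyl}-4H-chromen-4-one | Oc1cc(OCc2ccccc2)c(-c2cc(OCc3ccccc3)c(OCc3ccccc3)cc2-c2cc(=O)c3c(OCc4ccccc4)cc(OCc4ccccc4)cc3o2)c(OCc2ccccc2)c1 | intermediate
18 | 4-hydroxybenzoic acid | OC(=O)c1ccc(O)cc1 | starting material
19 | 4-{[(benzyloxy)carbonyl]oxy}benzoic acid | OC(=O)c1ccc(OC(=O)OCc2ccccc2)cc1 | intermediate
20 | 4-{[(benzyloxy)carbonyl]oxy}benzoyl chloride (not isolated) | O=C(Cl)c1ccc(OC(=O)OCc2ccccc2)cc1 | intermediate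
21 | tert-butyl 3-(4-{[(benzyloxy)carbonyl]oxy}phenyl)-3-oxopropanoate | CC(C)(C)OC(=O)CC(=O)c1ccc(OC(=O)OCc2ccccc2)cc1 | intermediate
22 | tert-butyl (3S)-3-(4-{[(benzyloxy)carbonyl]oxy}phenyl)-3-hydroxypropanoate | CC(C)(C)OC(=O)C[C@H](O)c1ccc(OC(=O)OCc2ccccc2)cc1 | intermediate
23 | tert-butyl (3R)-3-(4-{[(benzyloxy)carbonyl]oxy}phenyl)-3-(3,5-bis(benzyloxy)-4-{4,5-bis(benzyloxy)-2-[5,7-bis(benzyloxy)-4-oxo-4H-chromen-2-yl]phenyl}phenoxy)propanoate | CC(C)(C)OC(=O)C[C@H](c1ccc(OC(=O)OCc2ccccc2)cc1)Oc1cc(OCc2ccccc2)c(-c2cc(OCc3ccccc3)c(OCc3ccccc3)cc2-c2cc(=O)c3c(OCc4ccccc4)cc(OCc4ccccc4)cc3o2)c(OCc2ccccc2)c1 | intermediate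
24 | (3R)-3-(4-{[(benzyloxy)carbonyl]oxy}phenyl)-3-(3,5-bis(benzyloxy)-4-{4,5-bis(benzyloxy)-2-[5,7-bis(benzyloxy)-4-oxo-4H-chromen-2-yl]phenyl}phenoxy)propanoic acid | OC(=O)C[C@H](c1ccc(OC(=O)OCc2ccccc2)cc1)Oc1cc(OCc2ccccc2)c(-c2cc(OCc3ccccc3)c(OCc3ccccc3)cc2-c2cc(=O)c3c(OCc4ccccc4)cc(OCc4ccccc4)cc3o2)c(OCc2ccccc2)c1 | intermediate
25 | mixed anhydride of acid 24 with trifluoroacetic acid, (3R) (not isolated) | O=C(OC(=O)C(F)(F)F)C[C@H](c1ccc(OC(=O)OCc2ccccc2)cc1)Oc1cc(OCc2ccccc2)c(-c2cc(OCc3ccccc3)c(OCc3ccccc3)cc2-c2cc(=O)c3c(OCc4ccccc4)cc(OCc4ccccc4)cc3o2)c(OCc2ccccc2)c1 | intermediate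
26 | benzyl 4-[(2R)-5,7-bis(benzyloxy)-6-{4,5-bis(benzyloxy)-2-[5,7-bis(benzyloxy)-4-oxo-4H-chromen-2-yl]phenyl}-4-oxo-3,4-dihydro-2H-chromen-2-yl]phenyl carbonate | O=C1C[C@H](c2ccc(OC(=O)OCc3ccccc3)cc2)Oc2cc(OCc3ccccc3)c(-c3cc(OCc4ccccc4)c(OCc4ccccc4)cc3-c3cc(=O)c4c(OCc5ccccc5)cc(OCc5ccccc5)cc4o3)c(OCc3ccccc3)c21 | intermediate
27 | (2R)-6-[2-(5,7-dihydroxy-4-oxo-4H-chromen-2-yl)-4,5-dihydroxyphenyl]-5,7-dihydroxy-2-(4-hydroxyphenyl)-2,3-dihydro-4H-chromen-4-one | O=C1C[C@H](c2ccc(O)cc2)Oc2cc(O)c(-c3cc(O)c(O)cc3-c3cc(=O)c4c(O)cc(O)cc4o3)c(O)c21 | target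

**Step count and risks**

Total steps: 19. Longest linear sequence: 12 steps (steps 1–4, 8, 9, 11, 12, 16–19).

The three steps most likely to fail:

Step 18 (ring closure). In the acidic medium the benzylic C2–O1 bond may ionise, either before closure or afterwards through retro-oxa-Michael opening of the product. That would erode the 2R configuration or expel the phenol. Fallback, setting out from phenol 17 and returning to the route at target 27: the stereocentre is introduced only after ring C is closed. Mitsunobu etherification of 17 with tert-butyl 3-hydroxypropanoate should give tert-butyl 3-aryloxypropanoate F1. TFA cleavage gives 3-aryloxypropanoic acid F2, and TFAA closes it to C2-unsubstituted chroman-4-one F3 (the same acylation, now with nothing to ionise). Dehydrogenation (DDQ, dioxane, reflux) gives chromone F4. Rhodium-catalysed asymmetric 1,4-addition (Hayashi–Miyaura reaction; [Rh(OH)(cod)]2 with a chiral bisphosphine of the antipode that gives 2R) of 4-(benzyloxy)phenylboronic acid should then add ring B to C2 of F4 only, because the flavone of ring F is blocked at its β-carbon by ring E. This gives hepta-O-benzyl (2R)-flavanone F5, and hydrogenolysis under the conditions of step 19 gives 27.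

Step 16 (Mitsunobu etherification). Dehydration of the activated carbinol to the cinnamate, made easy by the acidic α-hydrogens of the ester, may outrun substitution, and partial SN1 leakage may erode the inversion. Fallback, setting out from phenol 17 and returning at acid 24: the carbinol partner is replaced by one without acidic α-hydrogens. 4-Hydroxybenzaldehyde and benzyl chloroformate give benzyl 4-formylphenyl carbonate F6. Keck allylation (allyltributylstannane, Ti(Oi-Pr)4, the BINOL enantiomer that gives the S carbinol) gives (S)-homoallylic alcohol F7. Mitsunobu reaction of F7 with 17 gives, with inversion, (R)-homoallyl aryl ether F8. Dihydroxylation of the terminal alkene (OsO4 cat., NMO) gives diol F9, NaIO4 cleaves it to β-aryloxy aldehyde F10 (Lemieux–Johnson sequence), and Pinnick oxidation gives 24, so that step 17 is bypassed as well.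

Step 4 (iododecarboxylation). Iodine may attack the two unsubstituted, strongly activated ring positions in addition to the ipso carbon (polyiodination), and the MOM acetal may be lost in hot iodine. Fallback, setting out from aldehyde 3 and returning at biaryl ester 10: the formyl carbon is excised by oxygen insertion, not by way of the acid. Dakin-type Baeyer–Villiger oxidation of 3 (mCPBA, CH2Cl2, 0 °C, migration of the electron-rich aryl group) gives aryl formate F11. Methanolysis (K2CO3, MeOH) gives 2,6-bis(benzyloxy)-4-(methoxymethoxy)phenol F12, and triflation (PhNTf2, Cs2CO3, THF) gives aryl triflate F13. F13 takes the place of iodide 5 in the Suzuki–Miyaura coupling with boronate 9 (Pd(OAc)2, XPhos, K3PO4) to give 10.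

**Further compounds**

F1 | step 18 | tert-butyl 3-(3,5-bis(benzyloxy)-4-{4,5-bis(benzyloxy)-2-[5,7-bis(benzyloxy)-4-oxo-4H-chromen-2-yl]phenyl}phenoxy)propanoate | CC(C)(C)OC(=O)CCOc1cc(OCc2ccccc2)c(-c2cc(OCc3ccccc3)c(OCc3ccccc3)cc2-c2cc(=O)c3c(OCc4ccccc4)cc(OCc4ccccc4)cc3o2)c(OCc2ccccc2)c1
F2 | step 18 | 3-(3,5-bis(benzyloxy)-4-{4,5-bis(benzyloxy)-2-[5,7-bis(benzyloxy)-4-oxo-4H-chromen-2-yl]phenyl}phenoxy)propanoic acid | OC(=O)CCOc1cc(OCc2ccccc2)c(-c2cc(OCc3ccccc3)c(OCc3ccccc3)cc2-c2cc(=O)c3c(OCc4ccccc4)cc(OCc4ccccc4)cc3o2)c(OCc2ccccc2)c1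
F3 | step 18 | 5,7-bis(benzyloxy)-6-{4,5-bis(benzyloxy)-2-[5,7-bis(benzyloxy)-4-oxo-4H-chromen-2-yl]phenyl}-2,3-dihydro-4H-chromen-4-one | O=C1CCOc2cc(OCc3ccccc3)c(-c3cc(OCc4ccccc4)c(OCc4ccccc4)cc3-c3cc(=O)c4c(OCc5ccccc5)cc(OCc5ccccc5)cc4o3)c(OCc3ccccc3)c21
F4 | step 18 | 5,7-bis(benzyloxy)-6-{4,5-bis(benzyloxy)-2-[5,7-bis(benzyloxy)-4-oxo-4H-chromen-2-yl]phenyl}-4H-chromen-4-one | O=c1ccoc2cc(OCc3ccccc3)c(-c3cc(OCc4ccccc4)c(OCc4ccccc4)cc3-c3cc(=O)c4c(OCc5ccccc5)cc(OCc5ccccc5)cc4o3)c(OCc3ccccc3)c12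
F5 | step 18 | (2R)-5,7-bis(benzyloxy)-2-[4-(benzyloxy)phenyl]-6-{4,5-bis(benzyloxy)-2-[5,7-bis(benzyloxy)-4-oxo-4H-chromen-2-yl]phenyl}-2,3-dihydro-4H-chromen-4-one | O=C1C[C@H](c2ccc(OCc3ccccc3)cc2)Oc2cc(OCc3ccccc3)c(-c3cc(OCc4ccccc4)c(OCc4ccccc4)cc3-c3cc(=O)c4c(OCc5ccccc5)cc(OCc5ccccc5)cc4o3)c(OCc3ccccc3)c21
F6 | step 16 | benzyl 4-formylphenyl carbonate | O=Cc1ccc(OC(=O)OCc2ccccc2)cc1
F7 | step 16 | benzyl 4-[(1S)-1-hydroxybut-3-en-1-yl]phenyl carbonate | C=CC[C@H](O)c1ccc(OC(=O)OCc2ccccc2)cc1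
F8 | step 16 | benzyl 4-[(1R)-1-(3,5-bis(benzyloxy)-4-{4,5-bis(benzyloxy)-2-[5,7-bis(benzyloxy)-4-oxo-4H-chromen-2-yl]phenyl}phenoxy)but-3-en-1-yl]phenyl carbonate | C=CC[C@H](c1ccc(OC(=O)OCc2ccccc2)cc1)Oc1cc(OCc2ccccc2)c(-c2cc(OCc3ccccc3)c(OCc3ccccc3)cc2-c2cc(=O)c3c(OCc4ccccc4)cc(OCc4ccccc4)cc3o2)c(OCc2ccccc2)c1
F9 | step 16 | benzyl 4-[(1R)-1-(aryloxy)-3,4-dihydroxybutyl]phenyl carbonate, aryloxy as in F8, mixture of epimers at the new carbinol | OCC(O)C[C@H](c1ccc(OC(=O)OCc2ccccc2)cc1)Oc1cc(OCc2ccccc2)c(-c2cc(OCc3ccccc3)c(OCc3ccccc3)cc2-c2cc(=O)c3c(OCc4ccccc4)cc(OCc4ccccc4)cc3o2)c(OCc2ccccc2)c1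
F10 | step 16 | benzyl 4-[(1R)-1-(aryloxy)-3-oxopropyl]phenyl carbonate, aryloxy as in F8 | O=CC[C@H](c1ccc(OC(=O)OCc2ccccc2)cc1)Oc1cc(OCc2ccccc2)c(-c2cc(OCc3ccccc3)c(OCc3ccccc3)cc2-c2cc(=O)c3c(OCc4ccccc4)cc(OCc4ccccc4)cc3o2)c(OCc2ccccc2)c1
F11 | step 4 | 2,6-bis(benzyloxy)-4-(methoxymethoxy)phenyl formate | O=COc1c(OCc2ccccc2)cc(OCOC)cc1OCc1ccccc1
F12 | step 4 | 2,6-bis(benzyloxy)-4-(methoxymethoxy)phenol | Oc1c(OCc2ccccc2)cc(OCOC)cc1OCc1ccccc1
F13 | step 4 | 2,6-bis(benzyloxy)-4-(methoxymethoxy)phenyl trifluoromethanesulfonate | O=S(=O)(Oc1c(OCc2ccccc2)cc(OCOC)cc1OCc1ccccc1)C(F)(F)F
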